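**Plan**

Rings are lettered A (2,4,6-trihydroxyphenoxy end) to J (3,4,5-trihydroxyphenoxy end). In B, D, F and H the oxygen on C1 is unhindered and the oxygen on C4 lies between two oxygenated carbons. In C, E, G and I, C1 (next to the only C–H) and C2 carry the two ether oxygens.
The retrosynthesis first cuts the 23 O–CH3 bonds of a methyl-protected decamer, then C1–C2 and C1–C6 of ring A. This works because ring A is a phloroglucinol (OH on C1, C3, C5) whose C4, between the C3 and C5 hydroxyls, bears the oxygen to ring B, so C2–C6 map onto a 3-aryloxypentane-2,4-dione and C1 onto a carbonate carbon.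
Next come the sp3 C4–O bond (phenol plus 3-chloropentane-2,4-dione) and the four ethers C2(C)–O–C1(D), C2(E)–O–C1(F), C2(G)–O–C1(H) and C2(I)–O–C1(J). These leave one two-ring phenol, used four times, and an iodide for ring J; the crowded C4–O–C1 ether inside that phenol is cut last.
In the forward direction the two-ring phenol is made once (formylation, Ullmann coupling, Baeyer–Villiger oxidation). The chain then grows from J by two rings per cycle (H–I, F–G, D–E, B–C), each cycle being an Ullmann coupling and a C–H borylation–iodination at the single unflanked C–H of the new end ring.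
Ring B is then hydroxylated at C1 and alkylated. Ring A, the only ring built from an open chain, arises last, and global demethylation ends the route.
The target has no stereocentre and no fixed axis, so no stereochemistry has to be set.

Key step: step 13

Assumption: all nine diaryl ether linkages rotate freely, so the target is one achiral compound; 21 and 23 are drawn as keto tautomers.

**Route**

Step 1
Reactants: 1 5-bromo-1,2,3-trimethoxybenzene
Product: 2 6-bromo-2,3,4-trimethoxybenzaldehyde
Conditions: Cl2CHOMe, TiCl4, CH2Cl2, −10 °C to rt; ice-water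
Reagents that add atoms: dichloromethyl methyl ether, COC(Cl)Cl; water, O
Why: Rieche formylation; the two free positions of 1 are equivalent by symmetry and each lies ortho and para to a methoxy group, so electrophilic substitution can only place the formyl group next to the bromine.

Step 2
Reactants: 2 6-bromo-2,3,4-trimethoxybenzaldehyde; 3 2,6-dimethoxyphenol
Product: 4 6-(2,6-dimethoxyphenoxy)-2,3,4-trimethoxybenzaldehyde
Conditions: CuI (10 mol %), picolinic acid (20 mol %), K3PO4, DMSO, 90 °C, argon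
Reagents that add atoms: none
Why: Ullmann diaryl ether synthesis; the bromide has a single ortho neighbour, a formyl group that activates it and can bind copper, and the CuI–picolinic acid system is established for di-ortho-substituted phenols, so the crowded C4–O–C1 ether is made once on small molecules.

Step 3
Reactants: 4 6-(2,6-dimethoxyphenoxy)-2,3,4-trimethoxybenzaldehyde
Product: 6 6-(2,6-dimethoxyphenoxy)-2,3,4-trimethoxyphenol (two-ring phenol), via aryl formate 5 (not isolated)
Conditions: mCPBA, CH2Cl2, 0 °C to rt; then K2CO3 (cat.), MeOH, rt, argon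
Reagents that add atoms: mCPBA, OOC(=O)c1cccc(Cl)c1
Why: Baeyer–Villiger oxidation; in the peracid adduct of an electron-rich benzaldehyde the aryl group migrates, and catalytic methanolysis of the formate should free the phenol on the carbon that becomes C2 of rings C, E, G and I.

Step 4
Reactants: 6 two-ring phenol; 7 5-iodo-1,2,3-trimethoxybenzene
Product: 8 1-(2,6-dimethoxyphenoxy)-3,4,5-trimethoxy-2-(3,4,5-trimethoxyphenoxy)benzene (H–J trimer)
Conditions: CuI (10 mol %), picolinic acid (20 mol %), K3PO4, DMSO, 90 °C, argon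
Reagents that add atoms: none
Why: Ullmann diaryl ether synthesis in its favourable pairing, a hindered phenoxide with an aryl iodide free of ortho substituents, run under argon so that the electron-rich phenol is not oxidised.

Step 5
Reactants: 8 H–J trimer
Product: 10 H–J trimer iodide (iodine on C1 of ring H), via trimer pinacol boronate 9 (not isolated)
Conditions: [Ir(OMe)(cod)]2 (2 mol %), dtbpy (4 mol %), B2pin2, THF, 80 °C; then CuI (10 mol %), 1,10-phenanthroline (20 mol %), KI, MeOH–THF–H2O, air, 80 °C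
Reagents that add atoms: bis(pinacolato)diboron, CC1(C)OB(OC1(C)C)B1OC(C)(C)C(C)(C)O1 (boryl group of 9); KI, [K+].[I-]
Why: Sterically governed iridium-catalysed C–H borylation followed by copper-catalysed iododeboronation with iodide; C1–H of ring H is the only C–H bond of 8 without an ortho substituent, so boron and then iodine should enter para to the ether oxygen.

Step 6
Reactants: 10 H–J trimer iodide; 6 two-ring phenol
Product: 11 permethylated F–J pentamer (C1 of ring F unsubstituted)
Conditions: CuI (10 mol %), picolinic acid (20 mol %), K3PO4, DMSO, 90 °C, argon; 6 in excess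
Reagents that add atoms: none
Why: Ullmann diaryl ether synthesis as in step 4; the valuable iodide is the limiting partner and is unhindered at the reacting carbon, while the readily made phenol is used in excess.

Step 7
Reactants: 11 F–J pentamer
Product: 13 F–J pentamer iodide (iodine on C1 of ring F), via pentamer pinacol boronate 12 (not isolated)
Conditions: [Ir(OMe)(cod)]2 (2 mol %), dtbpy (4 mol %), B2pin2, THF, 80 °C; then CuI (10 mol %), 1,10-phenanthroline (20 mol %), KI, MeOH–THF–H2O, air, 80 °C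
Reagents that add atoms: bis(pinacolato)diboron, CC1(C)OB(OC1(C)C)B1OC(C)(C)C(C)(C)O1 (boryl group of 12); KI, [K+].[I-]
Why: Iridium-catalysed C–H borylation and copper-catalysed iododeboronation as in step 5; every C–H of rings G to J lies between two oxygen substituents, which leaves C1–H of ring F as the only accessible site.

Step 8
Reactants: 13 F–J pentamer iodide; 6 two-ring phenol
Product: 14 permethylated D–J heptamer (C1 of ring D unsubstituted)
Conditions: CuI (10 mol %), picolinic acid (20 mol %), K3PO4, DMSO, 90 °C, argon; 6 in excess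
Reagents that add atoms: none
Why: Ullmann diaryl ether synthesis; the surroundings of the reacting iodide are the same as in step 6, so chain length should matter little.

Step 9
Reactants: 14 D–J heptamer
Product: 16 D–J heptamer iodide (iodine on C1 of ring D), via heptamer pinacol boronate 15 (not isolated)
Conditions: [Ir(OMe)(cod)]2 (3 mol %), dtbpy (6 mol %), B2pin2, THF, 80 °C; then CuI (10 mol %), 1,10-phenanthroline (20 mol %), KI, MeOH–THF–H2O, air, 80 °C
Reagents that add atoms: bis(pinacolato)diboron, CC1(C)OB(OC1(C)C)B1OC(C)(C)C(C)(C)O1 (boryl group of 15); KI, [K+].[I-]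
Why: Iridium-catalysed C–H borylation and copper-catalysed iododeboronation; C1–H of ring D is again the single C–H without an ortho substituent.

Step 10
Reactants: 16 D–J heptamer iodide; 6 two-ring phenol
Product: 17 permethylated B–J nonamer (C1 of ring B unsubstituted)
Conditions: CuI (10 mol %), picolinic acid (20 mol %), K3PO4, DMSO, 90 °C, argon; 6 in excess
Reagents that add atoms: none
Why: Ullmann diaryl ether synthesis, the fourth use of the same hindered phenoxide with an unhindered iodide.

Step 11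
Reactants: 17 B–J nonamer
Product: 19 B–J nonamer phenol (OH on C1 of ring B), via nonamer pinacol boronate 18 (not isolated)
Conditions: [Ir(OMe)(cod)]2 (3 mol %), dtbpy (6 mol %), B2pin2, THF, 80 °C; then 30% H2O2, aq. NaOH, THF, 0 °C
Reagents that add atoms: bis(pinacolato)diboron, CC1(C)OB(OC1(C)C)B1OC(C)(C)C(C)(C)O1 (boryl group of 18); hydrogen peroxide, OO
Why: One-pot C–H borylation and boronate oxidation; the same steric rule places boron on C1 of ring B, and the 1,2-aryl shift to peroxide oxygen turns it into the unhindered phenol without touching the ethers.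

Step 12
Reactants: 19 B–J nonamer phenol; 20 3-chloropentane-2,4-dione
Product: 21 3-aryloxypentane-2,4-dione (aryl = permethylated B–J nonamer bound through C1 of ring B)
Conditions: Cs2CO3, acetone, reflux; aq. NH4Cl
Reagents that add atoms: none
Why: Williamson-type SN2 O-alkylation of a phenoxide by an α-chloro-β-diketone, the standard entry to 3-aryloxypentane-2,4-diones, here with an unhindered phenol; it sets the future C4–O bond of ring A at an sp3 carbon.

Step 13
Reactants: 21 3-aryloxypentane-2,4-dione; 22 dimethyl carbonate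
Product: 24 decamer with ring A as free 1,3,5-triol (rings B–J methylated), via dioxo ester 23 (not isolated)
Conditions: LDA (3.3 equiv), THF, −78 to 0 °C; 22 (1.0 equiv), −78 to 0 °C; LDA (1.5 equiv), DMPU, 0 to 50 °C; degassed 1 M HCl, argon
Reagents that add atoms: none
Why: Proposed new method: LDA takes the C3 proton and then a methyl proton of 21, and the terminal carbon of this dianion, its most nucleophilic site, attacks 22 with loss of methoxide to give the enolate of dioxo ester 23 (bond C1–C2). More LDA deprotonates the remaining methyl group, whose carbanion attacks the ester carbonyl in a 6-exo-trig Claisen (Dieckmann-type) closure (bond C1–C6), and loss of a second methoxide followed by enolisation of the cyclic trione to the aromatic phloroglucinolate makes the closure irreversible. The closest known reaction types are the terminal acylation of β-diketone dianions by dialkyl carbonates and the base-induced Claisen cyclisation of 3,5-dioxoalkanoates or their enol ethers to phloroglucinols, but the two have not been run in one flask and not on a 3-aryloxy diketone. The step needs carbon rather than oxygen acylation, a single intermolecular acylation, and carbocyclisation rather than closure through the C5 enolate oxygen to a 4-hydroxy-2-pyranone: enol carbonates are returned by lithium methoxide to the more stable C-acylated enolate, 22 is limited to one equivalent, and full deprotonation of the methyl group makes carbon the stronger nucleophile. DMPU and gentle heating loosen the lithium chelates that hold the two chain ends apart, and the C4 aryloxy group helps because it clashes with both flanking chain carbons in the chelated form and so favours the conformer in which C6 can reach C1. The two methyl groups of 21 are equivalent, so either order of bond formation gives the same ring, no stereocentre is formed, and LDA neither metallates the aryl methyl ethers nor cleaves the diaryl ethers.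

Step 14
Reactants: 24 decamer with free ring A
Product: 25 target CNP0255890.0
Conditions: BBr3 (excess), CH2Cl2, −78 °C to rt, argon; degassed H2O; Sephadex LH-20 under argon
Reagents that add atoms: none
Why: Lewis-acid cleavage of aryl methyl ethers; bromide attacks only the methyl carbon of each boron-bound ether, so the 23 O–CH3 bonds should break while the nine diaryl ethers, which offer no sp3 carbon, stay intact.

**Compound list**

1 | 5-bromo-1,2,3-trimethoxybenzene | COc1cc(Br)cc(OC)c1OC | starting material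
2 | 6-bromo-2,3,4-trimethoxybenzaldehyde | COc1cc(Br)c(C=O)c(OC)c1OC | intermediate
3 | 2,6-dimethoxyphenol | COc1cccc(OC)c1O | starting material
4 | 6-(2,6-dimethoxyphenoxy)-2,3,4-trimethoxybenzaldehyde | COc1cccc(OC)c1Oc1cc(OC)c(OC)c(OC)c1C=O | intermediate
5 | 6-(2,6-dimethoxyphenoxy)-2,3,4-trimethoxyphenyl formate | COc1cccc(OC)c1Oc1cc(OC)c(OC)c(OC)c1OC=O | intermediate
6 | 6-(2,6-dimethoxyphenoxy)-2,3,4-trimethoxyphenol (two-ring phenol) | COc1cccc(OC)c1Oc1cc(OC)c(OC)c(OC)c1O | intermediate
7 | 5-iodo-1,2,3-trimethoxybenzene | COc1cc(I)cc(OC)c1OC | starting material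
8 | H–J trimer, 1-(2,6-dimethoxyphenoxy)-3,4,5-trimethoxy-2-(3,4,5-trimethoxyphenoxy)benzene | c1cc(OC)c(Oc2cc(OC)c(OC)c(OC)c2Oc2cc(OC)c(OC)c(OC)c2)c(OC)c1 | intermediate
9 | H–J trimer pinacol boronate (Bpin on C1 of ring H) | CC1(C)OB(OC1(C)C)c1cc(OC)c(Oc2cc(OC)c(OC)c(OC)c2Oc2cc(OC)c(OC)c(OC)c2)c(OC)c1 | intermediate
10 | H–J trimer iodide (I on C1 of ring H) | Ic1cc(OC)c(Oc2cc(OC)c(OC)c(OC)c2Oc2cc(OC)c(OC)c(OC)c2)c(OC)c1 | intermediate
11 | permethylated F–J pentamer | c1cc(OC)c(Oc2cc(OC)c(OC)c(OC)c2Oc2cc(OC)c(Oc3cc(OC)c(OC)c(OC)c3Oc3cc(OC)c(OC)c(OC)c3)c(OC)c2)c(OC)c1 | intermediate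
12 | F–J pentamer pinacol boronate (Bpin on C1 of ring F) | CC1(C)OB(OC1(C)C)c1cc(OC)c(Oc2cc(OC)c(OC)c(OC)c2Oc2cc(OC)c(Oc3cc(OC)c(OC)c(OC)c3Oc3cc(OC)c(OC)c(OC)c3)c(OC)c2)c(OC)c1 | intermediate
13 | F–J pentamer iodide (I on C1 of ring F) | Ic1cc(OC)c(Oc2cc(OC)c(OC)c(OC)c2Oc2cc(OC)c(Oc3cc(OC)c(OC)c(OC)c3Oc3cc(OC)c(OC)c(OC)c3)c(OC)c2)c(OC)c1 | intermediate
14 | permethylated D–J heptamer | c1cc(OC)c(Oc2cc(OC)c(OC)c(OC)c2Oc2cc(OC)c(Oc3cc(OC)c(OC)c(OC)c3Oc3cc(OC)c(Oc4cc(OC)c(OC)c(OC)c4Oc4cc(OC)c(OC)c(OC)c4)c(OC)c3)c(OC)c2)c(OC)c1 | intermediate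
15 | D–J heptamer pinacol boronate (Bpin on C1 of ring D) | CC1(C)OB(OC1(C)C)c1cc(OC)c(Oc2cc(OC)c(OC)c(OC)c2Oc2cc(OC)c(Oc3cc(OC)c(OC)c(OC)c3Oc3cc(OC)c(Oc4cc(OC)c(OC)c(OC)c4Oc4cc(OC)c(OC)c(OC)c4)c(OC)c3)c(OC)c2)c(OC)c1 | intermediate
16 | D–J heptamer iodide (I on C1 of ring D) | Ic1cc(OC)c(Oc2cc(OC)c(OC)c(OC)c2Oc2cc(OC)c(Oc3cc(OC)c(OC)c(OC)c3Oc3cc(OC)c(Oc4cc(OC)c(OC)c(OC)c4Oc4cc(OC)c(OC)c(OC)c4)c(OC)c3)c(OC)c2)c(OC)c1 | intermediate
17 | permethylated B–J nonamer | c1cc(OC)c(Oc2cc(OC)c(OC)c(OC)c2Oc2cc(OC)c(Oc3cc(OC)c(OC)c(OC)c3Oc3cc(OC)c(Oc4cc(OC)c(OC)c(OC)c4Oc4cc(OC)c(Oc5cc(OC)c(OC)c(OC)c5Oc5cc(OC)c(OC)c(OC)c5)c(OC)c4)c(OC)c3)c(OC)c2)c(OC)c1 | intermediate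
18 | B–J nonamer pinacol boronate (Bpin on C1 of ring B) | CC1(C)OB(OC1(C)C)c1cc(OC)c(Oc2cc(OC)c(OC)c(OC)c2Oc2cc(OC)c(Oc3cc(OC)c(OC)c(OC)c3Oc3cc(OC)c(Oc4cc(OC)c(OC)c(OC)c4Oc4cc(OC)c(Oc5cc(OC)c(OC)c(OC)c5Oc5cc(OC)c(OC)c(OC)c5)c(OC)c4)c(OC)c3)c(OC)c2)c(OC)c1 | intermediate
19 | B–J nonamer phenol (OH on C1 of ring B) | Oc1cc(OC)c(Oc2cc(OC)c(OC)c(OC)c2Oc2cc(OC)c(Oc3cc(OC)c(OC)c(OC)c3Oc3cc(OC)c(Oc4cc(OC)c(OC)c(OC)c4Oc4cc(OC)c(Oc5cc(OC)c(OC)c(OC)c5Oc5cc(OC)c(OC)c(OC)c5)c(OC)c4)c(OC)c3)c(OC)c2)c(OC)c1 | intermediate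
20 | 3-chloropentane-2,4-dione | CC(=O)C(Cl)C(C)=O | starting material
21 | 3-aryloxypentane-2,4-dione carrying the permethylated B–J nonamer on oxygen | CC(=O)C(C(C)=O)Oc1cc(OC)c(Oc2cc(OC)c(OC)c(OC)c2Oc2cc(OC)c(Oc3cc(OC)c(OC)c(OC)c3Oc3cc(OC)c(Oc4cc(OC)c(OC)c(OC)c4Oc4cc(OC)c(Oc5cc(OC)c(OC)c(OC)c5Oc5cc(OC)c(OC)c(OC)c5)c(OC)c4)c(OC)c3)c(OC)c2)c(OC)c1 | intermediate
22 | dimethyl carbonate | COC(=O)OC | starting material
23 | methyl 4-aryloxy-3,5-dioxohexanoate (aryl = permethylated B–J nonamer) | COC(=O)CC(=O)C(C(C)=O)Oc1cc(OC)c(Oc2cc(OC)c(OC)c(OC)c2Oc2cc(OC)c(Oc3cc(OC)c(OC)c(OC)c3Oc3cc(OC)c(Oc4cc(OC)c(OC)c(OC)c4Oc4cc(OC)c(Oc5cc(OC)c(OC)c(OC)c5Oc5cc(OC)c(OC)c(OC)c5)c(OC)c4)c(OC)c3)c(OC)c2)c(OC)c1 | intermediate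
24 | decamer with ring A as free triol and rings B–J methylated | Oc1cc(O)c(Oc2cc(OC)c(Oc3cc(OC)c(OC)c(OC)c3Oc3cc(OC)c(Oc4cc(OC)c(OC)c(OC)c4Oc4cc(OC)c(Oc5cc(OC)c(OC)c(OC)c5Oc5cc(OC)c(Oc6cc(OC)c(OC)c(OC)c6Oc6cc(OC)c(OC)c(OC)c6)c(OC)c5)c(OC)c4)c(OC)c3)c(OC)c2)c(O)c1 | intermediate
25 | CNP0255890.0 | Oc1cc(O)c(Oc2cc(O)c(Oc3cc(O)c(O)c(O)c3Oc3cc(O)c(Oc4cc(O)c(O)c(O)c4Oc4cc(O)c(Oc5cc(O)c(O)c(O)c5Oc5cc(O)c(Oc6cc(O)c(O)c(O)c6Oc6cc(O)c(O)c(O)c6)c(O)c5)c(O)c4)c(O)c3)c(O)c2)c(O)c1 | target

**Count and risks**

Total step count: 14. Longest linear sequence: 14 steps (1 → 2 → 4 → 6 → 8 → 10 → 11 → 13 → 14 → 16 → 17 → 19 → 21 → 24 → 25). Phenol 6 is made once and enters in steps 4, 6, 8 and 10.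

Step 13. The polyanion of the open-chain ester may fail to close because its ester is part of an enolate. It may also close through oxygen to the pyranone, or the second methyl group may be acylated by a further carbonate molecule. The fallback gives up building ring A from an open chain and attaches it as a finished ring by the coupling already used four times. It sets out from 17. The borylation–iodination of steps 5, 7 and 9, passing through 18, should give the B–J nonamer iodide F1. Ullmann coupling of F1 with commercial 2,4,6-trimethoxyphenol (CuI, picolinic acid, K3PO4, DMSO, 90 °C, argon) puts the hindered oxygen on the nucleophile and should give the permethylated decamer F2. BBr3 then cleaves all 26 methyl ethers, and the route is rejoined at 25.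

Step 14. Ether cleavage may stop part-way when partly cleaved boron aryloxides leave the solution, and the pyrogallol rings may oxidise in air during isolation. The fallback replaces direct isolation by a protect–purify–release sequence. It sets out from 24. The crude BBr3 product is not isolated but acetylated (Ac2O, pyridine) to the decamer hexacosaacetate F3. F3 is stable in air, can be separated from under-cleaved material on silica gel, and allows that material to be returned to the cleavage. HCl-catalysed methanolysis in degassed MeOH then rejoins the route at 25.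

Step 9. On the long, electron-rich chain the iododeboronation under air may be accompanied by protodeboronation or by iodination of the activated internal rings. The fallback avoids any halogen and changes the coupling from a halide-based to a boron-based one. It sets out from 14. Borylation to 15 followed by NaIO4 and NH4OAc in acetone–water should give the D–J heptamer boronic acid F4. Chan–Lam coupling of F4 with 6 (Cu(OAc)2, pyridine, 4 Å molecular sieves, CH2Cl2, dry air, rt) then rejoins the route at 17.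

**Further compounds**

F1 | step 13 | B–J nonamer iodide (I on C1 of ring B) | Ic1cc(OC)c(Oc2cc(OC)c(OC)c(OC)c2Oc2cc(OC)c(Oc3cc(OC)c(OC)c(OC)c3Oc3cc(OC)c(Oc4cc(OC)c(OC)c(OC)c4Oc4cc(OC)c(Oc5cc(OC)c(OC)c(OC)c5Oc5cc(OC)c(OC)c(OC)c5)c(OC)c4)c(OC)c3)c(OC)c2)c(OC)c1
F2 | step 13 | permethylated decamer (26 methyl ethers) | COc1cc(OC)c(Oc2cc(OC)c(Oc3cc(OC)c(OC)c(OC)c3Oc3cc(OC)c(Oc4cc(OC)c(OC)c(OC)c4Oc4cc(OC)c(Oc5cc(OC)c(OC)c(OC)c5Oc5cc(OC)c(Oc6cc(OC)c(OC)c(OC)c6Oc6cc(OC)c(OC)c(OC)c6)c(OC)c5)c(OC)c4)c(OC)c3)c(OC)c2)c(OC)c1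
F3 | step 14 | decamer hexacosaacetate | CC(=O)Oc1cc(OC(C)=O)c(Oc2cc(OC(C)=O)c(Oc3cc(OC(C)=O)c(OC(C)=O)c(OC(C)=O)c3Oc3cc(OC(C)=O)c(Oc4cc(OC(C)=O)c(OC(C)=O)c(OC(C)=O)c4Oc4cc(OC(C)=O)c(Oc5cc(OC(C)=O)c(OC(C)=O)c(OC(C)=O)c5Oc5cc(OC(C)=O)c(Oc6cc(OC(C)=O)c(OC(C)=O)c(OC(C)=O)c6Oc6cc(OC(C)=O)c(OC(C)=O)c(OC(C)=O)c6)c(OC(C)=O)c5)c(OC(C)=O)c4)c(OC(C)=O)c3)c(OC(C)=O)c2)c(OC(C)=O)c1
F4 | step 9 | D–J heptamer boronic acid (B(OH)2 on C1 of ring D) | OB(O)c1cc(OC)c(Oc2cc(OC)c(OC)c(OC)c2Oc2cc(OC)c(Oc3cc(OC)c(OC)c(OC)c3Oc3cc(OC)c(Oc4cc(OC)c(OC)c(OC)c4Oc4cc(OC)c(OC)c(OC)c4)c(OC)c3)c(OC)c2)c(OC)c1
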